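**Retrosynthetic overview**
1. Target 11 ⇒ primary allylic CH2–O ester bond (Mitsunobu) ⇒ hydroxymethyl enoate 8 + angelic acid 9.
2. 8 ⇒ syn-hydroalumination of an ynoate and trapping with CH2O (sets the Z-alkene) ⇒ but-2-ynoate 6.
3. 6 ⇒ benzylic C–O bond with the S centre, by enantioselective Markovnikov addition of but-2-ynoic acid 5 to propenylphenol 4.
4. 4 ⇒ Wittig olefination of aldehyde 1 with phosphonium salt 2.
5. No ring is formed; the arene comes intact from 1 and the phenol stays unprotected throughout.

Assumption: 1, 5 and 9 are bought; the (R,R)-catalyst of step 2 is assumed to give the (S)-ester, and if the first run shows the opposite sense the (S,S)-catalyst is used in the same route.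

**Step 1**
Reactants: 1 3-hydroxy-4,5-dimethoxybenzaldehyde; 2 ethyltriphenylphosphonium bromide
Product: 4 2,3-dimethoxy-5-[(Z)-prop-1-en-1-yl]phenol (Z-major Z/E mixture), via ethylidenetriphenylphosphorane 3 (not isolated)
Conditions: 2 (1.4 equiv), KOtBu (2.5 equiv), THF, 0 °C; then 1, 0 °C → rt, 3 h; aq NH4Cl
Reagents that add atoms: none
Why: Wittig olefination in which one extra equivalent of base carries the phenol as its phenoxide (meta to CHO, so the aldehyde stays electrophilic); the Z/E ratio does not matter because both isomers give the same benzylic radical in step 2.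

**Step 2**
Reactants: 4 2,3-dimethoxy-5-[(Z)-prop-1-en-1-yl]phenol (Z/E mixture); 5 but-2-ynoic acid
Product: 6 (1S)-1-(3-hydroxy-4,5-dimethoxyphenyl)propyl but-2-ynoate
Conditions: 5 (4 equiv), Co(II) complex of (R,R)-N,N'-bis[5-tert-butyl-3-(3,5-di-tert-butylphenyl)salicylidene]-1,2-diphenylethane-1,2-diamine (5 mol %), N-fluoro-2,4,6-trimethylpyridinium triflate (1.5 equiv), PhSiH3 (1.2 equiv), PhCF3/acetone, −30 °C, Ar, dark; aq NaHCO3; Et3N-deactivated silica
Reagents that add atoms: none
Why: Proposed new method: an intermolecular, enantioselective Markovnikov hydroacyloxylation of an acyclic β-methylstyrene by cobalt-hydride hydrogen-atom transfer and radical-polar crossover, in which the Co(III)–H (from the Co(III) fluoride and PhSiH3) gives H• to the CH3-bearing alkene carbon of either isomer, the p-methoxy-stabilised benzylic radical is captured by the chiral Co(II) salen and oxidised to a catalyst-bound alkylcobalt(IV), and but-2-ynoate (pKa about 2.6, fully ionised by the collidine released, while the phenol is not) displaces cobalt at the benzylic carbon inside the chiral pocket, forming the C–O bond and setting C1 as S; the closest known reaction type is the Co(salen)/N-fluoropyridinium/silane Mukaiyama-type hydroalkoxylation and hydroacyloxylation of alkenes, established in racemic intermolecular form and enantioselectively in ring-forming cases, and the ynoate and the aryl OH are poor hydrogen-atom acceptors so they should be spared.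

**Step 3**
Reactants: 6 (1S)-1-(3-hydroxy-4,5-dimethoxyphenyl)propyl but-2-ynoate
Product: 8 (1S)-1-(3-hydroxy-4,5-dimethoxyphenyl)propyl (2Z)-2-(hydroxymethyl)but-2-enoate, via α-(diisobutylalanyl) enoate 7 (not isolated)
Conditions: DIBAL-H (2.3 equiv), NMO (2.6 equiv), THF, 0 °C, 2 h; then CH2O gas (from dry paraformaldehyde, 160 °C, N2 stream), −20 °C → rt; aq Rochelle salt
Reagents that add atoms: formaldehyde C=O
Why: Vinylalumination (1,4-hydroalumination of an ynoate followed by aldol-type addition, giving a β-substituted Morita–Baylis–Hillman-type adduct), in which the N-oxide-complexed hydride adds H and Al syn across the alkyne without reducing the ester, the first equivalent being spent on the phenol, and CH2O replaces Al with retention so that the β-methyl ends cis to the ester (Z) while the benzylic centre is not touched.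

**Step 4**
Reactants: 8 (1S)-1-(3-hydroxy-4,5-dimethoxyphenyl)propyl (2Z)-2-(hydroxymethyl)but-2-enoate; 9 angelic acid, (Z)-2-methylbut-2-enoic acid
Product: 11 (1S)-1-(3-hydroxy-4,5-dimethoxyphenyl)propyl (2Z)-2-({[(2Z)-2-methylbut-2-enoyl]oxy}methyl)but-2-enoate (target CNP0282120.1), via alkoxytriphenylphosphonium angelate 10 (not isolated)
Conditions: PPh3 (1.3 equiv), DIAD (1.3 equiv), THF, 0 °C, 15 min; then 8 and 9 (1.5 equiv) in THF, 0 °C, 1 h
Reagents that add atoms: none
Why: Mitsunobu esterification, in which the primary allylic alcohol is activated as its oxyphosphonium and displaced (SN2) by angelate oxygen, so the angeloyl carbonyl is never activated and cannot isomerise to tiglate, the carboxylic acid (pKa about 4.3) outcompetes the hindered phenol (pKa about 10) as pronucleophile, and pre-forming the betaine leaves no free phosphine to scramble either Z-alkene.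

**Compound list**
1 | 3-hydroxy-4,5-dimethoxybenzaldehyde | O=Cc1cc(O)c(OC)c(OC)c1 | starting material
2 | ethyltriphenylphosphonium bromide | CC[P+](c1ccccc1)(c1ccccc1)c1ccccc1.[Br-] | starting material
3 | ethylidenetriphenylphosphorane | CC=P(c1ccccc1)(c1ccccc1)c1ccccc1 | intermediate (not isolated)
4 | 2,3-dimethoxy-5-[(Z)-prop-1-en-1-yl]phenol (Z-major Z/E mixture; Z isomer drawn) | C/C=C\c1cc(O)c(OC)c(OC)c1 | intermediate
5 | but-2-ynoic acid | CC#CC(=O)O | starting material
6 | (1S)-1-(3-hydroxy-4,5-dimethoxyphenyl)propyl but-2-ynoate | CC#CC(=O)O[C@@H](CC)c1cc(O)c(OC)c(OC)c1 | intermediate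
7 | (1S)-1-{3-[(diisobutylalanyl)oxy]-4,5-dimethoxyphenyl}propyl 2-(diisobutylalanyl)but-2-enoate, methyl cis to the ester (Al and H cis) | C/C=C(/[Al](CC(C)C)CC(C)C)C(=O)O[C@@H](CC)c1cc(O[Al](CC(C)C)CC(C)C)c(OC)c(OC)c1 | intermediate (not isolated)
8 | (1S)-1-(3-hydroxy-4,5-dimethoxyphenyl)propyl (2Z)-2-(hydroxymethyl)but-2-enoate | C/C=C(/CO)C(=O)O[C@@H](CC)c1cc(O)c(OC)c(OC)c1 | intermediate
9 | angelic acid, (Z)-2-methylbut-2-enoic acid | C/C=C(/C)C(=O)O | starting material
10 | {(2Z)-2-[(1S)-1-(3-hydroxy-4,5-dimethoxyphenyl)propoxycarbonyl]but-2-en-1-yl}oxytriphenylphosphonium (Z)-2-methylbut-2-enoate | C/C=C(/CO[P+](c1ccccc1)(c1ccccc1)c1ccccc1)C(=O)O[C@@H](CC)c1cc(O)c(OC)c(OC)c1.C/C=C(/C)C(=O)[O-] | intermediate (not isolated)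
11 | (1S)-1-(3-hydroxy-4,5-dimethoxyphenyl)propyl (2Z)-2-({[(2Z)-2-methylbut-2-enoyl]oxy}methyl)but-2-enoate | C/C=C(/C)C(=O)OC/C(=C/C)C(=O)O[C@@H](CC)c1cc(O)c(OC)c(OC)c1 | target

**Totals**
Total steps: 4. Longest linear sequence: 4 (1 → 4 → 6 → 8 → 11).

**Three steps most likely to fail**

Step 2 (proposed new reaction). The level and sense of enantioinduction are unknown. The phenol of a second molecule could compete as O-nucleophile. The electron-rich benzylic ester of a fairly strong acid can ionise and racemise if it meets acid, hence the cold, buffered work-up. The ee would be checked by chiral HPLC against material from the fallback. Fallback by known chemistry, setting out from 1 and coming back at 6: silylate 1 (TBSCl, imidazole, DMF) to 3-[(tert-butyldimethylsilyl)oxy]-4,5-dimethoxybenzaldehyde F1. Add Et2Zn (2 equiv) under catalysis by (−)-DAIB, (2S)-3-exo-(dimethylamino)isoborneol (5 mol %), in toluene at 0 °C; ethyl is delivered to the Si face and gives (1S)-1-{3-[(tert-butyldimethylsilyl)oxy]-4,5-dimethoxyphenyl}propan-1-ol F2. Acylate with 5 (DCC, 5 mol % DMAP, CH2Cl2, −20 → 0 °C), with retention, to (1S)-1-{3-[(tert-butyldimethylsilyl)oxy]-4,5-dimethoxyphenyl}propyl but-2-ynoate F3. Cleave the aryl silyl ether with TBAF/AcOH (THF, 0 °C) to reach 6. Here the stereocentre is set by C–C bond formation and the C–O bond by ordinary acylation.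

Step 3. The hydride could attack the ester in a 1,2 sense. The aluminium allenolate form could leak Z/E. Lewis-acidic aluminium could cleave the benzylic C–O bond. Fallback setting out from 6 and coming back at 8: Pd(PPh3)4-catalysed syn-hydrostannation with Bu3SnH (THF, 0 °C) gives (1S)-1-(3-hydroxy-4,5-dimethoxyphenyl)propyl (2E)-2-(tributylstannyl)but-2-enoate F4. Iododestannylation (I2, CH2Cl2, 0 °C, dark) gives, with retention, (1S)-1-(3-hydroxy-4,5-dimethoxyphenyl)propyl (2E)-2-iodobut-2-enoate F5. Stille coupling with (tributylstannyl)methanol (Pd2(dba)3, AsPh3, CuI, DMF, 50 °C) installs the CH2OH with retention and gives 8. The alkene geometry is then set by a Pd-catalysed syn addition instead of by the aluminium reagent.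

Step 4. Risks are SN2' attack giving the branched 3-acyloxy-2-methylene isomer, O-alkylation of the phenol, and phosphine-induced Z → E drift. Fallback setting out from 8 and coming back at 11: convert 8 (CBr4, PPh3, CH2Cl2, −20 °C) into (1S)-1-(3-hydroxy-4,5-dimethoxyphenyl)propyl (2E)-2-(bromomethyl)but-2-enoate F6 and use it at once. Displace bromide with preformed caesium angelate, caesium (Z)-2-methylbut-2-enoate F7 (from 9 and 0.5 equiv Cs2CO3 in MeOH, dried), in DMF at 0 °C to give 11. Electrophile and nucleophile are made separately, no betaine or free phosphine meets the product, and the carboxylate salt is too weak a base to deprotonate the phenol.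

**Further compounds**
F1 | step 2 | 3-[(tert-butyldimethylsilyl)oxy]-4,5-dimethoxybenzaldehyde | O=Cc1cc(O[Si](C)(C)C(C)(C)C)c(OC)c(OC)c1
F2 | step 2 | (1S)-1-{3-[(tert-butyldimethylsilyl)oxy]-4,5-dimethoxyphenyl}propan-1-ol | CC[C@H](O)c1cc(O[Si](C)(C)C(C)(C)C)c(OC)c(OC)c1
F3 | step 2 | (1S)-1-{3-[(tert-butyldimethylsilyl)oxy]-4,5-dimethoxyphenyl}propyl but-2-ynoate | CC#CC(=O)O[C@@H](CC)c1cc(O[Si](C)(C)C(C)(C)C)c(OC)c(OC)c1
F4 | step 3 | (1S)-1-(3-hydroxy-4,5-dimethoxyphenyl)propyl (2E)-2-(tributylstannyl)but-2-enoate | C/C=C(/[Sn](CCCC)(CCCC)CCCC)C(=O)O[C@@H](CC)c1cc(O)c(OC)c(OC)c1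
F5 | step 3 | (1S)-1-(3-hydroxy-4,5-dimethoxyphenyl)propyl (2E)-2-iodobut-2-enoate | C/C=C(/I)C(=O)O[C@@H](CC)c1cc(O)c(OC)c(OC)c1
F6 | step 4 | (1S)-1-(3-hydroxy-4,5-dimethoxyphenyl)propyl (2E)-2-(bromomethyl)but-2-enoate | C/C=C(/CBr)C(=O)O[C@@H](CC)c1cc(O)c(OC)c(OC)c1
F7 | step 4 | caesium (Z)-2-methylbut-2-enoate (caesium angelate) | C/C=C(/C)C(=O)[O-].[Cs+]
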